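The C3–C4–C5 unit is treated as a latent 2-oxyallyl cation and C1=C2 as a cyclic enol ether tied to O9. Numbering is daucane: C1 quaternary (methyl), C2–C3 ring CH2CH2, C4 isopropyl carbinol, C5 ring-fusion CH, C6 ester carbon, C8(=C14H2), C9 carbinol, C10. Because O9 is 1,3 to C1 and cis to C2 on the seven-membered ring, it is bonded to C2 as a 4-methyl-2,3-dihydrofuran. A silyl-triflate-catalysed intramolecular (3+2) cycloaddition of a cis-epoxy enol silane with this enol ether forms C1–C5 and C2–C3, closes both carbocycles at once, sets C1 from C9 and brings O6 from the epoxide. The precursor is an acyclic epoxy enol silane carrying the dihydrofuran.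

Key step: step 8

Remark: in the two catalyst-controlled steps (2 and 6) the ligand enantiomer is the one that delivers the stated configuration; pent-4-ynal is taken as commercially available; "11,12,13-trinor" means that the isopropyl group is still absent.

Step 1
Reactants: 1 pent-4-ynal; 2 formaldehyde
Product: 3 2-methylidenepent-4-ynal
Conditions: 37% aq. CH2O, pyrrolidine (10 mol%), propionic acid (10 mol%), iPrOH, 45 °C
Reagents that add atoms: formaldehyde 2, C=O
Why: Organocatalytic α-methylenation (Mannich condensation, then loss of the amine) turns the aldehyde α-CH2 into the C8=C14 methylidene and leaves the alkyne alone.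

Step 2
Reactants: 3 2-methylidenepent-4-ynal; 4 2-methoxypropene
Product: 6 (4S)-4-hydroxy-5-methylideneoct-7-yn-2-one, via enol ether 5 (not isolated)
Conditions: Ti(OiPr)4 (5 mol%), 2-[(3-bromo-5-tert-butyl-2-hydroxybenzylidene)amino]-2'-hydroxy-1,1'-binaphthyl (5 mol%), 3,5-di-tert-butylsalicylic acid (5 mol%), 4 as solvent, 0 °C; then 2 M HCl, Et2O, 0 °C
Reagents that add atoms: 2-methoxypropene 4, COC(C)=C; water, O
Why: A catalytic enantioselective ene-type (Mukaiyama-type) aldol addition of the acetone enol ether adds 1,2 to the enal, the ligand fixes C9 as S, and acid hydrolysis of the enol ether gives the methyl ketone.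

Step 3
Reactants: 6 (4S)-4-hydroxy-5-methylideneoct-7-yn-2-one; 7 (trimethylsilyl)diazomethane
Product: 8 (2S)-4-methyl-2-(pent-1-en-4-yn-2-yl)-2,3-dihydrofuran
Conditions: 7 (2.5 equiv), n-BuLi (2.4 equiv), THF, −78 °C; then 6, −78 °C → rt; aq. work-up
Reagents that add atoms: (trimethylsilyl)diazomethane 7, C[Si](C)(C)C=[N+]=[N-]
Why: Lithiated 7 converts the ketone into an alkylidene carbene (Colvin-type olefination, loss of N2) that inserts 1,5 into the O–H/O–Li bond at C9, a known route from β-hydroxy ketones to 2,3-dihydrofurans that does not touch C9.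

Step 4
Reactants: 8 (2S)-4-methyl-2-(pent-1-en-4-yn-2-yl)-2,3-dihydrofuran; 9 N-methoxy-N-methylacetamide
Product: 10 6-[(2S)-4-methyl-2,3-dihydrofuran-2-yl]hept-6-en-3-yn-2-one
Conditions: n-BuLi (1.05 equiv), THF, −78 °C; then 9, −78 → 0 °C; aq. work-up
Reagents that add atoms: N-methoxy-N-methylacetamide 9, CON(C)C(C)=O
Why: Acylation of the lithium acetylide with an N-methoxy-N-methylamide (Weinreb ketone synthesis) stops at the ynone because the chelated tetrahedral adduct survives until work-up.

Step 5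
Reactants: 10 6-[(2S)-4-methyl-2,3-dihydrofuran-2-yl]hept-6-en-3-yn-2-one
Product: 11 (3Z)-6-[(2S)-4-methyl-2,3-dihydrofuran-2-yl]hepta-3,6-dien-2-one
Conditions: H2 (1 atm), Pd/CaCO3 poisoned with Pb(OAc)2, quinoline, EtOAc, 0 °C; used at once
Reagents that add atoms: none
Why: Semihydrogenation of the alkyne on poisoned palladium (syn addition of H2) gives the cis-enone and spares the 1,1-disubstituted alkene and the enol ether.

Step 6
Reactants: 11 (3Z)-6-[(2S)-4-methyl-2,3-dihydrofuran-2-yl]hepta-3,6-dien-2-one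
Product: 12 1-[(2S,3S)-3-{2-[(2S)-4-methyl-2,3-dihydrofuran-2-yl]prop-2-en-1-yl}oxiran-2-yl]ethan-1-one
Conditions: Yb(OiPr)3 (10 mol%), 3-(hydroxymethyl)-1,1'-bi-2-naphthol (10 mol%), tBuOOH, 4 Å MS, THF, rt
Reagents that add atoms: tert-butyl hydroperoxide, CC(C)(C)OO
Why: Nucleophilic (Weitz–Scheffer-type) epoxidation under ytterbium binaphthoxide catalysis, a catalyst type that keeps the cis geometry of cis-enones, should set C5 and C6 (both S) by ligand control without attacking the electron-rich alkenes.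

Step 7
Reactants: 12 1-[(2S,3S)-3-{2-[(2S)-4-methyl-2,3-dihydrofuran-2-yl]prop-2-en-1-yl}oxiran-2-yl]ethan-1-one
Product: 13 triethyl({1-[(2S,3S)-3-{2-[(2S)-4-methyl-2,3-dihydrofuran-2-yl]prop-2-en-1-yl}oxiran-2-yl]ethenyl}oxy)silane
Conditions: TESOTf (1.2 equiv), Et3N (2 equiv), CH2Cl2, −78 °C; Et3N-buffered work-up
Reagents that add atoms: triethylsilyl trifluoromethanesulfonate, CC[Si](CC)(CC)OS(=O)(=O)C(F)(F)F
Why: Soft enolisation with silyl triflate and amine gives the only possible silyl enol ether, because the other α-carbon is the epoxide carbon.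

Step 8
Reactants: 13 triethyl({1-[(2S,3S)-3-{2-[(2S)-4-methyl-2,3-dihydrofuran-2-yl]prop-2-en-1-yl}oxiran-2-yl]ethenyl}oxy)silane
Product: 14 (1R,2S,5R,6S,9S)-2,9-epoxy-6-(triethylsilyloxy)-11,12,13-trinordauc-8(14)-en-4-one
Conditions: TESOTf (10 mol%), CH2Cl2, −78 → −40 °C; Et3N quench
Reagents that add atoms: none
Why: Proposed new method: the silyl cation opens the cis-epoxide at C5, where the silyl enol ether stabilises the developing 2-siloxyallyl cation, while C1 of the dihydrofuran (the enol-ether β-carbon) attacks C5 from the backside; the oxolanylium ion at C2 is then captured by the enol-silane carbon C3, and the silyl group passes to the next epoxide, so the triflate is catalytic. The closest known reactions are the silyl-triflate-catalysed (4+3) cycloadditions of epoxy enol silanes with furans and the (3+2) cycloadditions of 2-oxyallyl cations with enol ethers that give cyclopentanones; a (3+2) reaction of an epoxy enol silane with a tethered enol ether is not known. The seven-membered ring closes by 7-exo-trig attack of the enol ether with endo opening of the epoxide (both epoxide carbons end up in the ring), and the cyclopentanone closes by a 5-(enolendo)-exo-trig Mukaiyama addition, the closure common to all oxyallyl (3+2) cycloadditions. C5 is set by inversion of the (2S,3S)-epoxide and C6 is carried over; C1 is set by C9, because the four-atom tether from C9 can reach C1 only on its own face of the dihydrofuran (a bicyclo[4.2.1] bridge); C2 follows from the obligatory cis fusion of the oxolane and cyclopentanone rings. The step needs C5-over-C6 regioselectivity in the epoxide opening (secured by the enol silane), preference for the enol ether over the C8=C14 alkene (far more nucleophilic, and the methylidene could only close a 5-endo ring), and the cis-epoxide, because only the C5 epimer formed from it by inversion places C3 within reach of C2; the C1–C5 ring fusion is therefore cis here and is corrected in step 10.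

Step 9
Reactants: 14 (1R,2S,5R,6S,9S)-2,9-epoxy-6-(triethylsilyloxy)-11,12,13-trinordauc-8(14)-en-4-one
Product: 15 (1S,5R,6S,9S)-9-(tert-butyldimethylsilyloxy)-6-(triethylsilyloxy)-11,12,13-trinordauca-2,8(14)-dien-4-one
Conditions: TBSOTf (1.5 equiv), Et3N (3 equiv), CH2Cl2, −78 → 0 °C
Reagents that add atoms: tert-butyldimethylsilyl trifluoromethanesulfonate, CC(C)(C)[Si](C)(C)OS(=O)(=O)C(F)(F)F
Why: Silyl enol ether formation toward C3 and silyl-triflate-assisted β-elimination of the bridging ether oxygen (retro-oxa-Michael opening of a β-alkoxy ketone) should release the cyclopentenone and leave O9 as its TBS ether.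

Step 10
Reactants: 15 (1S,5R,6S,9S)-9-(tert-butyldimethylsilyloxy)-6-(triethylsilyloxy)-11,12,13-trinordauca-2,8(14)-dien-4-one
Product: 17 (1R,5S,6S,9S)-9-(tert-butyldimethylsilyloxy)-6-(triethylsilyloxy)-11,12,13-trinordauc-8(14)-en-4-one (trans-fused), via cis-fused ketone 16 (not isolated)
Conditions: [(Ph3P)CuH]6 (5 mol%), H2 (35 bar), tBuOH, PhH, rt; then DBU (0.3 equiv), PhMe, rt
Reagents that add atoms: none
Why: Copper hydride conjugate reduction saturates only the enone C2=C3, and base-mediated enolisation then equilibrates C5 to the trans-fused ketone, which is expected to be favoured because C4, O6 and O9 are then all equatorial on the chair cycloheptane.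

Step 11
Reactants: 17 trans-fused ketone; 18 isopropylmagnesium chloride
Product: 20 (1R,4R,5S,6S,9S)-9-(tert-butyldimethylsilyloxy)dauc-8(14)-ene-4,6-diol, via triethylsilyl ether 19 (not isolated)
Conditions: 18 (3 equiv), CeCl3 (3 equiv), THF, −78 → 0 °C; then 1 M HCl, THF, 0 °C
Reagents that add atoms: isopropylmagnesium chloride 18, CC(C)[Mg]Cl
Why: Organocerium 1,2-addition (low basicity, so no enolisation or β-elimination) should occur on the cyclopentanone face that carries H5, opposite the angular methyl group and the C5–C6 bond, which sets C4 as R, and dilute acid then removes only the more labile triethylsilyl ether.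

Step 12
Reactants: 21 4-hydroxybenzoic acid
Product: 23 4-[(tert-butyldimethylsilyl)oxy]benzoic acid, via silyl ester 22 (not isolated)
Conditions: TBSCl (2.5 equiv), imidazole (5 equiv), DMF, rt; then K2CO3 (cat.), MeOH/THF/H2O, rt; acidify to pH 4
Reagents that add atoms: tert-butyldimethylsilyl chloride, CC(C)(C)[Si](C)(C)Cl
Why: Double silylation followed by selective hydrolysis of the labile silyl ester (silyl ether protection) leaves only the phenol protected.

Step 13
Reactants: 20 (1R,4R,5S,6S,9S)-9-(tert-butyldimethylsilyloxy)dauc-8(14)-ene-4,6-diol; 23 4-[(tert-butyldimethylsilyl)oxy]benzoic acid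
Product: 24 (1R,4R,5S,6S,9S)-9-(tert-butyldimethylsilyloxy)-4-hydroxydauc-8(14)-en-6-yl 4-[(tert-butyldimethylsilyl)oxy]benzoate
Conditions: DCC (1.5 equiv), DMAP (0.5 equiv), CH2Cl2, rt
Reagents that add atoms: 4-[(tert-butyldimethylsilyl)oxy]benzoic acid 23, CC(C)(C)[Si](C)(C)Oc1ccc(cc1)C(O)=O
Why: Steglich esterification acylates the secondary C6 hydroxyl, since the tertiary C4 hydroxyl is unreactive and O9 is silylated.

Step 14
Reactants: 24 bis-silylated ester
Product: 25 Ferugin, (1R,4R,5S,6S,9S)-4,9-dihydroxydauc-8(14)-en-6-yl 4-hydroxybenzoate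
Conditions: TBAF (3 equiv), AcOH (3 equiv), THF, 0 °C → rt
Reagents that add atoms: none
Why: Fluoride-mediated desilylation removes the aryl and the allylic TBS ethers, and the acetic acid buffer keeps the benzoate from migrating or cleaving.

Compound list
1 | pent-4-ynal | C#CCCC=O | starting material
2 | formaldehyde | C=O | starting material
3 | 2-methylidenepent-4-ynal | C#CCC(=C)C=O | intermediate
4 | 2-methoxypropene | COC(C)=C | starting material
5 | (4S)-2-methoxy-5-methylideneoct-1-en-7-yn-4-ol | C=C(OC)C[C@H](O)C(=C)CC#C | intermediate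
6 | (4S)-4-hydroxy-5-methylideneoct-7-yn-2-one | CC(=O)C[C@H](O)C(=C)CC#C | intermediate
7 | (trimethylsilyl)diazomethane | C[Si](C)(C)C=[N+]=[N-] | starting material
8 | (2S)-4-methyl-2-(pent-1-en-4-yn-2-yl)-2,3-dihydrofuran | CC1=CO[C@@H](C1)C(=C)CC#C | intermediate
9 | N-methoxy-N-methylacetamide | CON(C)C(C)=O | starting material
10 | 6-[(2S)-4-methyl-2,3-dihydrofuran-2-yl]hept-6-en-3-yn-2-one | CC(=O)C#CCC(=C)[C@@H]1CC(C)=CO1 | intermediate
11 | (3Z)-6-[(2S)-4-methyl-2,3-dihydrofuran-2-yl]hepta-3,6-dien-2-one | CC(=O)/C=C\CC(=C)[C@@H]1CC(C)=CO1 | intermediate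
12 | 1-[(2S,3S)-3-{2-[(2S)-4-methyl-2,3-dihydrofuran-2-yl]prop-2-en-1-yl}oxiran-2-yl]ethan-1-one (cis-epoxide) | CC(=O)[C@H]1O[C@H]1CC(=C)[C@@H]2CC(C)=CO2 | intermediate
13 | triethyl({1-[(2S,3S)-3-{2-[(2S)-4-methyl-2,3-dihydrofuran-2-yl]prop-2-en-1-yl}oxiran-2-yl]ethenyl}oxy)silane | C=C(O[Si](CC)(CC)CC)[C@H]1O[C@H]1CC(=C)[C@@H]2CC(C)=CO2 | intermediate
14 | (1R,2S,5R,6S,9S)-2,9-epoxy-6-(triethylsilyloxy)-11,12,13-trinordauc-8(14)-en-4-one (cis-fused cyclopentanone and cycloheptane, oxygen bridge C2–O–C9) | O=C1C[C@@H]2O[C@H]3C[C@]2(C)[C@@H]1[C@@H](O[Si](CC)(CC)CC)CC3=C | intermediate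
15 | (1S,5R,6S,9S)-9-(tert-butyldimethylsilyloxy)-6-(triethylsilyloxy)-11,12,13-trinordauca-2,8(14)-dien-4-one | O=C1C=C[C@]2(C)C[C@H](O[Si](C)(C)C(C)(C)C)C(=C)C[C@H](O[Si](CC)(CC)CC)[C@H]12 | intermediate
16 | (1R,5R,6S,9S)-9-(tert-butyldimethylsilyloxy)-6-(triethylsilyloxy)-11,12,13-trinordauc-8(14)-en-4-one (cis-fused) | O=C1CC[C@]2(C)C[C@H](O[Si](C)(C)C(C)(C)C)C(=C)C[C@H](O[Si](CC)(CC)CC)[C@H]12 | intermediate
17 | (1R,5S,6S,9S)-9-(tert-butyldimethylsilyloxy)-6-(triethylsilyloxy)-11,12,13-trinordauc-8(14)-en-4-one (trans-fused) | O=C1CC[C@]2(C)C[C@H](O[Si](C)(C)C(C)(C)C)C(=C)C[C@H](O[Si](CC)(CC)CC)[C@@H]12 | intermediate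
18 | isopropylmagnesium chloride | CC(C)[Mg]Cl | starting material
19 | (1R,4R,5S,6S,9S)-9-(tert-butyldimethylsilyloxy)-6-(triethylsilyloxy)dauc-8(14)-en-4-ol | CC(C)[C@]1(O)CC[C@]2(C)C[C@H](O[Si](C)(C)C(C)(C)C)C(=C)C[C@H](O[Si](CC)(CC)CC)[C@@H]12 | intermediate
20 | (1R,4R,5S,6S,9S)-9-(tert-butyldimethylsilyloxy)dauc-8(14)-ene-4,6-diol | CC(C)[C@]1(O)CC[C@]2(C)C[C@H](O[Si](C)(C)C(C)(C)C)C(=C)C[C@H](O)[C@@H]12 | intermediate
21 | 4-hydroxybenzoic acid | OC(=O)c1ccc(O)cc1 | starting material
22 | tert-butyldimethylsilyl 4-[(tert-butyldimethylsilyl)oxy]benzoate | CC(C)(C)[Si](C)(C)OC(=O)c1ccc(O[Si](C)(C)C(C)(C)C)cc1 | intermediate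
23 | 4-[(tert-butyldimethylsilyl)oxy]benzoic acid | CC(C)(C)[Si](C)(C)Oc1ccc(cc1)C(O)=O | intermediate
24 | (1R,4R,5S,6S,9S)-9-(tert-butyldimethylsilyloxy)-4-hydroxydauc-8(14)-en-6-yl 4-[(tert-butyldimethylsilyl)oxy]benzoate | CC(C)[C@]1(O)CC[C@]2(C)C[C@H](O[Si](C)(C)C(C)(C)C)C(=C)C[C@H](OC(=O)c3ccc(O[Si](C)(C)C(C)(C)C)cc3)[C@@H]12 | intermediate
25 | Ferugin, (1R,4R,5S,6S,9S)-4,9-dihydroxydauc-8(14)-en-6-yl 4-hydroxybenzoate | CC(C)[C@]1(O)CC[C@]2(C)C[C@H](O)C(=C)C[C@H](OC(=O)c3ccc(O)cc3)[C@@H]12 | target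

Total step count: 14. Longest linear sequence: 13 steps (steps 1–11, 13 and 14); step 12 is a one-step side branch.

Steps most likely to fail

Step 8 (Proposed new method). The epoxy enol silane may rearrange under the Lewis acid (1,2-shift to a dicarbonyl), or the enol ether may oligomerise, faster than the seven-membered ring closes; the sequence may also stop after the first C–C bond. The fallback makes the two bonds one at a time by known reactions; it sets out from 12 and comes back at 14. MgI2 (Et2O/PhMe, −60 °C) opens the epoxy ketone at the carbon next to the carbonyl to give (3R,4S)-4-hydroxy-3-iodo-6-[(2S)-4-methyl-2,3-dihydrofuran-2-yl]hept-6-en-2-one F1, and TESCl/imidazole gives its triethylsilyl ether F2. An iodine-atom-transfer radical cyclisation (Et3B, air, PhH; then MeOH, 2,6-lutidine) forms C1–C5 by 7-exo attack of the α-keto radical on the enol ether, on the face fixed by C9, and the α-iodo ether is trapped as the bicyclic keto methyl acetal F3. TESOTf/Et3N converts the methyl ketone into the silyl enol ether F4, and catalytic TMSOTf closes C2–C3 by intramolecular Mukaiyama addition to the cyclic oxocarbenium ion to give 14. The C5 epimer of F3 that cannot close would be recycled by base equilibration.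

Step 10. The enolate may lose the C6 silyloxy group by β-elimination, or the equilibrium may not favour the trans ring fusion. The fallback replaces thermodynamic equilibration by kinetic protonation; it sets out from 16 (isolated by leaving out DBU) and comes back at 20. HF·pyridine (THF, 0 °C) removes the triethylsilyl group to give the cis-fused (1R,5R,6S,9S)-9-(tert-butyldimethylsilyloxy)-6-hydroxy-11,12,13-trinordauc-8(14)-en-4-one F5. LiN(iPr)2 (2.2 equiv, THF, −78 °C) forms the chelated lithium alkoxide–enolate, which no longer carries a bulky group on the H5 face. Kinetic protonation with 2,6-di-tert-butylphenol opposite the angular methyl group should then give the trans-fused (1R,5S,6S,9S)-9-(tert-butyldimethylsilyloxy)-6-hydroxy-11,12,13-trinordauc-8(14)-en-4-one F6. Organocerium addition as in step 11, with one more equivalent for the free hydroxyl and without the acid treatment, gives 20.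

Step 6. The cis-enone, or the peroxy-enolate formed from it, may isomerise before ring closure and give the trans-epoxide, and enantiocontrol may be insufficient. The fallback sets the epoxide from a carbinol stereocentre instead; it sets out from 10 and comes back at 12. Asymmetric transfer hydrogenation (RuCl[(S,S)-TsDPEN](p-cymene), iPrOH) gives (2S)-6-[(2S)-4-methyl-2,3-dihydrofuran-2-yl]hept-6-en-3-yn-2-ol F7. Semihydrogenation as in step 5 gives (2S,3Z)-6-[(2S)-4-methyl-2,3-dihydrofuran-2-yl]hepta-3,6-dien-2-ol F8. Hydroxyl-directed epoxidation (tBuOOH, VO(acac)2, PhMe, 0 °C), threo-selective through allylic 1,3-strain, gives (1S)-1-[(2R,3S)-3-{2-[(2S)-4-methyl-2,3-dihydrofuran-2-yl]prop-2-en-1-yl}oxiran-2-yl]ethan-1-ol F9. Dess–Martin periodinane (NaHCO3, CH2Cl2) then gives 12.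

Further compounds
F1 | step 8 | (3R,4S)-4-hydroxy-3-iodo-6-[(2S)-4-methyl-2,3-dihydrofuran-2-yl]hept-6-en-2-one | CC(=O)[C@H](I)[C@@H](O)CC(=C)[C@@H]1CC(C)=CO1
F2 | step 8 | (3R,4S)-3-iodo-6-[(2S)-4-methyl-2,3-dihydrofuran-2-yl]-4-(triethylsilyloxy)hept-6-en-2-one | CC(=O)[C@H](I)[C@@H](O[Si](CC)(CC)CC)CC(=C)[C@@H]1CC(C)=CO1
F3 | step 8 | 1-[8-methoxy-1-methyl-5-methylidene-3-(triethylsilyloxy)-7-oxabicyclo[4.2.1]nonan-2-yl]ethan-1-one (mixture at C2 and C8 of the bicycle) | COC1O[C@H]2C[C@]1(C)C(C(C)=O)[C@@H](O[Si](CC)(CC)CC)CC2=C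
F4 | step 8 | triethylsilyl enol ether of F3 | COC1O[C@H]2C[C@]1(C)C(C(=C)O[Si](CC)(CC)CC)[C@@H](O[Si](CC)(CC)CC)CC2=C
F5 | step 10 | (1R,5R,6S,9S)-9-(tert-butyldimethylsilyloxy)-6-hydroxy-11,12,13-trinordauc-8(14)-en-4-one (cis-fused) | O=C1CC[C@]2(C)C[C@H](O[Si](C)(C)C(C)(C)C)C(=C)C[C@H](O)[C@H]12
F6 | step 10 | (1R,5S,6S,9S)-9-(tert-butyldimethylsilyloxy)-6-hydroxy-11,12,13-trinordauc-8(14)-en-4-one (trans-fused) | O=C1CC[C@]2(C)C[C@H](O[Si](C)(C)C(C)(C)C)C(=C)C[C@H](O)[C@@H]12
F7 | step 6 | (2S)-6-[(2S)-4-methyl-2,3-dihydrofuran-2-yl]hept-6-en-3-yn-2-ol | C[C@H](O)C#CCC(=C)[C@@H]1CC(C)=CO1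
F8 | step 6 | (2S,3Z)-6-[(2S)-4-methyl-2,3-dihydrofuran-2-yl]hepta-3,6-dien-2-ol | C[C@H](O)/C=C\CC(=C)[C@@H]1CC(C)=CO1
F9 | step 6 | (1S)-1-[(2R,3S)-3-{2-[(2S)-4-methyl-2,3-dihydrofuran-2-yl]prop-2-en-1-yl}oxiran-2-yl]ethan-1-ol | C[C@H](O)[C@H]1O[C@H]1CC(=C)[C@@H]2CC(C)=CO2
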